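**Retrosynthetic overview**

1. Target 22 is a spirolactone-type 6,7-seco-ent-kauranoid (ent-kaurane atom numbers are used for every compound). The C6 aldehyde comes last from the primary alcohol, the exocyclic enone from dehydration of a C16 methyl carbinol, and ring D (C15–C16) from a carbene-catalysed aldehyde–ketone benzoin closure on 18.
2. Key disconnection: the δ-lactone ring C7–C8–C9–C10–C20–O of 18 is opened at C7–C8 and C9–C10. This gives ring A alkene carbonate 9 and ring C enal 16, two fragments of similar size joined at the bond between quaternary C10 and C9.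
3. Enabling feature: C8 is the α-carbon and C9 the β-carbon of the C15 carbonyl, and the second carbonyl on C8 (C7) is tied through O and C20 to the spiro carbon C10 of ring A. A C10 radical (hydrogen atom transfer to a C10=C1 alkene) can therefore add to C9, and the C8 enolate that results can be acylated by a carbonate on the C20 oxygen.
4. Ring A: 2,6-dimethylbenzoic acid is dearomatised (Birch), the prochiral diene is desymmetrised by asymmetric epoxidation and opened with acetic acid, which sets C3, C4 and C5. Ring C: acetoacetate plus two molecules of acrolein, then aldol condensation; C13 stays epimerisable (acetyl) and is fixed when ring D closes.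
5. Order of ring formation: ring A (from the arene) and ring C separately, the lactone ring in the key step, ring D last.

Key step: step 11

Assumption on the chemistry: the L-fructose-derived enantiomer of the Shi ketone is taken as the one that epoxidises the required enantiotopic alkene of 4 (inferred from the usual facial sense of this catalyst class with 1-substituted cyclohexenes); if the sense is opposite, the D-fructose-derived ketone takes its place.

**Route**

Step 1
Reactants: 1 2,6-dimethylbenzoic acid
Product: 2 2,6-dimethylcyclohexa-2,5-diene-1-carboxylic acid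
Conditions: Li, NH3(l)/THF, −78 °C; NH4Cl
Reagents that add atoms: none
Why: Birch reduction of a benzoic acid protonates the para carbon and then the ipso carbon, so the arene is dearomatised to the 2,5-diene acid whose sp3 carbon becomes C5 and whose two methyl-bearing alkenes (future C3=C4 and C10=C1) are enantiotopic.

Step 2
Reactants: 2 2,6-dimethylcyclohexa-2,5-diene-1-carboxylic acid
Product: 3 (2,6-dimethylcyclohexa-2,5-dien-1-yl)methanol
Conditions: LiAlH4, THF, 0 °C → rt
Reagents that add atoms: none
Why: Hydride reduction of the carboxylic acid gives the primary alcohol (future C6) and leaves the unconjugated diene untouched.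

Step 3
Reactants: 3 (2,6-dimethylcyclohexa-2,5-dien-1-yl)methanol
Product: 4 TBDPS ether of 3
Conditions: TBDPSCl, imidazole, DMF, rt
Reagents that add atoms: tert-butyl(chloro)diphenylsilane, CC(C)(C)[Si](Cl)(c1ccccc1)c1ccccc1
Why: Silylation of the primary alcohol gives a bulky, acid-stable ether that later shields one face of ring A and survives the acetolysis of step 5.

Step 4
Reactants: 4 TBDPS ether of 3
Product: 5 anti monoepoxide (3S,4R,5R)
Conditions: 1,2:4,5-di-O-isopropylidene-β-L-erythro-2,3-hexodiulo-2,6-pyranose (L-fructose-derived Shi ketone, 30 mol %), KHSO5 (as 2KHSO5·KHSO4·K2SO4), K2CO3, n-Bu4NHSO4, MeCN/CH2(OMe)2/aq Na2B4O7, 0 °C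
Reagents that add atoms: potassium peroxymonosulfate, [K+].[O-]S(=O)(=O)OO
Why: Shi asymmetric epoxidation of a trisubstituted alkene is used group-selectively: the CH2OTBDPS group on the sp3 carbon restricts the dioxirane to the opposite face of both alkenes and the chiral ketone then selects one of the two enantiotopic alkenes, which sets C3, C4 and C5 together, while the slower mismatched second epoxidation should remove the minor enantiomer.

Step 5
Reactants: 5 anti monoepoxide
Product: 6 hydroxy acetate (3S,4S,5R)
Conditions: AcOH, NaOAc, 45 °C
Reagents that add atoms: acetic acid, CC(=O)O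
Why: Acid-mediated epoxide acetolysis takes place at the tertiary carbon C4 with inversion (trans-diaxial opening in the half-chair that keeps CH2OTBDPS equatorial), so the C4 acetate ends cis to C6 and trans to the C3 hydroxyl, which is the pattern of the target.

Step 6
Reactants: 6 hydroxy acetate
Product: 7 TBS ether of 6
Conditions: TBSOTf, 2,6-lutidine, CH2Cl2, −40 → 0 °C
Reagents that add atoms: tert-butyldimethylsilyl trifluoromethanesulfonate, CC(C)(C)[Si](C)(C)OS(=O)(=O)C(F)(F)F
Why: Silyl ether formation protects the C3 alcohol through the radical step and the later dehydration without base that could move the neighbouring acetate.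

Step 7
Reactants: 7 TBS ether of 6
Product: 8 allylic alcohol (C20 hydroxyl)
Conditions: SeO2 (0.3 equiv), t-BuOOH (2 equiv), CH2Cl2, 0 °C → rt
Reagents that add atoms: tert-butyl hydroperoxide, CC(C)(C)OO (oxygen relayed by the SeO2 catalyst)
Why: SeO2 allylic (Riley) oxidation proceeds by ene reaction and [2,3]-sigmatropic shift at a substituent of the more substituted alkene carbon C10, where the methyl group should react in preference to the hindered C5 methine, so C20 is oxygenated and the C10=C1 alkene stays in place.

Step 8
Reactants: 8 allylic alcohol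
Product: 9 phenyl carbonate of 8
Conditions: PhOCOCl, pyridine, CH2Cl2, 0 °C
Reagents that add atoms: phenyl chloroformate, O=C(Cl)Oc1ccccc1
Why: Acylation of the primary allylic alcohol installs the future lactone carbonyl C7 on the C20 oxygen as a carbonate with phenoxide as its leaving group.

Step 9
Reactants: 10 tert-butyl acetoacetate, 11 acrolein
Product: 13 tert-butyl 2-acetyl-5-oxo-2-(3-oxopropyl)pentanoate, via mono-Michael adduct 12 (not isolated)
Conditions: acrolein (2.3 equiv in total), Et3N (10 mol %), MeCN, 0 °C → rt
Reagents that add atoms: acrolein (second equivalent), C=CC=O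
Why: Base-catalysed Michael addition of the β-keto ester to acrolein gives mono-adduct 12, whose remaining acidic α-hydrogen allows a second Michael addition to another molecule of acrolein, so the seven-carbon dialdehyde chain is built around the carbon that becomes C13.

Step 10
Reactants: 13 tert-butyl 2-acetyl-5-oxo-2-(3-oxopropyl)pentanoate
Product: 16 5-acetylcyclohex-1-ene-1-carbaldehyde (racemic), via keto acid 14 (not isolated), via keto dialdehyde 15 (not isolated)
Conditions: CF3CO2H, CH2Cl2, rt → 40 °C; then dibenzylammonium trifluoroacetate (20 mol %), toluene, 50 °C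
Reagents that add atoms: none
Why: Acidolysis of the tert-butyl ester and decarboxylation of the β-keto acid give the symmetrical keto dialdehyde, and ammonium-catalysed intramolecular aldol condensation (enamine of one aldehyde arm onto the other aldehyde) closes ring C as the conjugated enal, with C13 racemic but epimerisable next to the ketone.

Step 11
Reactants: 9 phenyl carbonate (ring A fragment), 16 5-acetylcyclohex-1-ene-1-carbaldehyde (3 equiv)
Product: 18 spirolactone aldehyde (both C13 epimers), via iron enolate 17 (not isolated)
Conditions: Fe(acac)3 (50 mol %), Ph(i-PrO)SiH2 (2.5 equiv), THF, 0 °C → rt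
Reagents that add atoms: none
Why: Proposed new method: the trivalent iron hydride formed from Fe(acac)3 and the silane transfers a hydrogen atom to C1 of the trisubstituted alkene of 9, the tertiary C10 radical adds to C9 (the β-carbon of enal 16), divalent iron reduces the α-formyl radical to iron enolate 17, and its carbon C8 attacks the carbonate carbonyl C7 and expels phenoxide; the closest known reaction type is the iron-hydride-initiated radical–polar crossover annulation in which a Giese addition is followed by an intramolecular aldol reaction, and the only change is that the enolate is trapped by Claisen-type acylation on an aryl carbonate. The δ-lactone ring closes in the 6-(enolexo)-exo-trig mode by acyl substitution at C7. C10 is controlled by ring A, where the axial C4 acetoxy group blocks its own face so that C9 enters equatorially and trans to the C5 substituent; C9 is controlled by the same radical, because in the favoured staggered transition state H9 sits in the sector between C20 and C5 that the CH2OTBDPS group closes, C11 lies anti to C20 and C8 lies next to C1, which is also the rotamer from which C8 reaches C7; C8 is controlled by the tether, because allylic 1,3-strain in the exocyclic enolate holds C10 axial on ring C so that C7 is delivered to the same face and the lactone is cis-fused with the formyl group axial. The step needs chemoselective hydrogen atom transfer (secured by the electron-rich alkene of 9 against the acceptor alkene of 16), C-acylation ahead of protonation (secured by the aprotic medium, the six-membered transition state and the phenoxide leaving group) and face selectivity at C9 and C10 (secured by the C4 and C5 substituents of 9), whereas C13 is not controlled and need not be.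

Step 12
Reactants: 18 spirolactone aldehyde (both C13 epimers)
Product: 19 ring D acyloin
Conditions: 2-(pentafluorophenyl)-6,7-dihydro-5H-pyrrolo[2,1-c][1,2,4]triazol-2-ium tetrafluoroborate (20 mol %), DBU (1 equiv), THF, 40 °C
Reagents that add atoms: none
Why: In this carbene-catalysed intramolecular crossed benzoin reaction the Breslow intermediate of the C15 aldehyde adds to the C16 ketone and closes ring D as the bicyclo[3.2.1]octane; only the C13 epimer with the acetyl group cis to C15 can cyclise and DBU equilibrates the other through the ketone enolate, so C13 is set by the ring closure itself.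

Step 13
Reactants: 19 ring D acyloin
Product: 20 bis-silyl enone
Conditions: methyl N-(triethylammoniosulfonyl)carbamate (Burgess reagent), toluene, 60 °C
Reagents that add atoms: none
Why: Burgess dehydration (syn elimination of the sulfamate ester) of the tertiary ketol can only remove a methyl hydrogen because the other β-position is the C13 bridgehead, so the 16-methylene-15-ketone results.

Step 14
Reactants: 20 bis-silyl enone
Product: 21 diol
Conditions: HF·pyridine, pyridine/THF, 0 °C → rt
Reagents that add atoms: none
Why: Fluoride-mediated desilylation under acidic, non-basic conditions frees the C3 and C6 hydroxyls while the enone, the lactone and the tertiary acetate are tolerated.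

Step 15
Reactants: 21 diol
Product: 22 CNP0199571.1 (target)
Conditions: 2,2,6,6-tetramethylpiperidin-1-oxyl (TEMPO, 10 mol %), PhI(OAc)2, CH2Cl2, rt
Reagents that add atoms: none
Why: Oxoammonium (TEMPO) oxidation is selective for the primary C6 alcohol over the hindered axial C3 alcohol and is mild enough not to eliminate the β-acetoxy group or epimerise C5, whose configuration (formyl equatorial) is also the thermodynamic one.

**Compound list**

1 | 2,6-dimethylbenzoic acid | Cc1cccc(C)c1C(=O)O | starting material
2 | 2,6-dimethylcyclohexa-2,5-diene-1-carboxylic acid | CC1=CCC=C(C)C1C(=O)O | intermediate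
3 | (2,6-dimethylcyclohexa-2,5-dien-1-yl)methanol | CC1=CCC=C(C)C1CO | intermediate
4 | tert-butyl[(2,6-dimethylcyclohexa-2,5-dien-1-yl)methoxy]diphenylsilane | CC1=CCC=C(C)C1CO[Si](c1ccccc1)(c1ccccc1)C(C)(C)C | intermediate
5 | tert-butyl{[(1R,2R,6S)-1,3-dimethyl-7-oxabicyclo[4.1.0]hept-3-en-2-yl]methoxy}diphenylsilane (3S,4R,5R in target numbering; oxirane anti to CH2OTBDPS) | CC1=CC[C@@H]2O[C@]2(C)[C@H]1CO[Si](c1ccccc1)(c1ccccc1)C(C)(C)C | intermediate
6 | (1S,2R,6S)-2-({[tert-butyl(diphenyl)silyl]oxy}methyl)-6-hydroxy-1,3-dimethylcyclohex-3-en-1-yl acetate (3S,4S,5R; OAc cis to CH2OTBDPS, OH trans to OAc) | CC1=CC[C@H](O)[C@@](C)(OC(C)=O)[C@H]1CO[Si](c1ccccc1)(c1ccccc1)C(C)(C)C | intermediate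
7 | (1S,2R,6S)-6-{[tert-butyl(dimethyl)silyl]oxy}-2-({[tert-butyl(diphenyl)silyl]oxy}methyl)-1,3-dimethylcyclohex-3-en-1-yl acetate | CC1=CC[C@H](O[Si](C)(C)C(C)(C)C)[C@@](C)(OC(C)=O)[C@H]1CO[Si](c1ccccc1)(c1ccccc1)C(C)(C)C | intermediate
8 | (1S,2R,6S)-6-{[tert-butyl(dimethyl)silyl]oxy}-2-({[tert-butyl(diphenyl)silyl]oxy}methyl)-3-(hydroxymethyl)-1-methylcyclohex-3-en-1-yl acetate | OCC1=CC[C@H](O[Si](C)(C)C(C)(C)C)[C@@](C)(OC(C)=O)[C@H]1CO[Si](c1ccccc1)(c1ccccc1)C(C)(C)C | intermediate
9 | (1S,2R,6S)-6-{[tert-butyl(dimethyl)silyl]oxy}-2-({[tert-butyl(diphenyl)silyl]oxy}methyl)-1-methyl-3-{[(phenoxycarbonyl)oxy]methyl}cyclohex-3-en-1-yl acetate (ring A fragment) | O=C(Oc1ccccc1)OCC1=CC[C@H](O[Si](C)(C)C(C)(C)C)[C@@](C)(OC(C)=O)[C@H]1CO[Si](c1ccccc1)(c1ccccc1)C(C)(C)C | intermediate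
10 | tert-butyl acetoacetate (tert-butyl 3-oxobutanoate) | CC(=O)CC(=O)OC(C)(C)C | starting material
11 | acrolein (prop-2-enal) | C=CC=O | starting material
12 | mono-Michael adduct: tert-butyl 2-acetyl-5-oxopentanoate (racemic) | CC(=O)C(CCC=O)C(=O)OC(C)(C)C | intermediate (not isolated)
13 | tert-butyl 2-acetyl-5-oxo-2-(3-oxopropyl)pentanoate | CC(=O)C(CCC=O)(CCC=O)C(=O)OC(C)(C)C | intermediate
14 | 2-acetyl-5-oxo-2-(3-oxopropyl)pentanoic acid | CC(=O)C(CCC=O)(CCC=O)C(=O)O | intermediate (not isolated)
15 | 4-acetylheptanedial | CC(=O)C(CCC=O)CCC=O | intermediate (not isolated)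
16 | 5-acetylcyclohex-1-ene-1-carbaldehyde (racemic; ring C fragment) | O=CC1=CCCC(C(C)=O)C1 | intermediate
17 | iron enolate of the Giese adduct, drawn as the free enolate anion (C8=C15 enolate, C9–C10 bond formed, phenyl carbonate still on the C20 oxygen; 3S,4S,5R,9S,10R) | [O-]C=C1CC(C(C)=O)CC[C@H]1[C@@]1(CC[C@H](O[Si](C)(C)C(C)(C)C)[C@@](C)(OC(C)=O)[C@H]1CO[Si](c1ccccc1)(c1ccccc1)C(C)(C)C)COC(=O)Oc1ccccc1 | intermediate (not isolated)
18 | spirolactone aldehyde: δ-lactone (C7–O–C20) spiro at C10 to ring A and cis-fused at C8–C9 to ring C; C8 formyl (C15), C13 acetyl (both C13 epimers), C3 OTBS, C4 OAc and CH3, C5 CH2OTBDPS; 3S,4S,5R,8S,9S,10R | O=C[C@]23CC(C(C)=O)CC[C@H]2[C@@]1(CC[C@H](O[Si](C)(C)C(C)(C)C)[C@@](C)(OC(C)=O)[C@H]1CO[Si](c1ccccc1)(c1ccccc1)C(C)(C)C)COC3=O | intermediate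
19 | ring D acyloin: 16-hydroxy-16-methyl-15-ketone in the bicyclo[3.2.1]octane (C16 configuration undefined), otherwise as 18; 3S,4S,5R,8S,9S,10R,13R | CC1(O)C(=O)[C@]23C[C@H]1CC[C@H]2[C@@]1(CC[C@H](O[Si](C)(C)C(C)(C)C)[C@@](C)(OC(C)=O)[C@H]1CO[Si](c1ccccc1)(c1ccccc1)C(C)(C)C)COC3=O | intermediate
20 | bis-silyl enone: 16-methylene-15-ketone, C3 OTBS, C4 OAc, C5 CH2OTBDPS; 3S,4S,5R,8S,9S,10R,13R | C=C1C(=O)[C@]23C[C@H]1CC[C@H]2[C@@]1(CC[C@H](O[Si](C)(C)C(C)(C)C)[C@@](C)(OC(C)=O)[C@H]1CO[Si](c1ccccc1)(c1ccccc1)C(C)(C)C)COC3=O | intermediate
21 | diol: C3 hydroxyl and C6 primary hydroxyl free, otherwise as 20 | C=C1C(=O)[C@]23C[C@H]1CC[C@H]2[C@@]1(CC[C@H](O)[C@@](C)(OC(C)=O)[C@H]1CO)COC3=O | intermediate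
22 | CNP0199571.1: (3S,4S,5S,8S,9S,10R,13R)-4-acetoxy-3-hydroxy-15-oxo-6,7-seco-nor-ent-kaur-16-en-6-al 7,20-lactone (C5 is S here and R in 5–9 and 17–21 only because the priorities at C5 change) | C=C1C(=O)[C@]23C[C@H]1CC[C@H]2[C@@]1(CC[C@H](O)[C@@](C)(OC(C)=O)[C@H]1C=O)COC3=O | target

Total step count: 15
Longest linear sequence: 13 steps (steps 1–8 and 11–15)

**Steps most likely to fail**

Step 11 (Proposed new method). What may go wrong: slow addition of the hindered tertiary radical to the β-substituted enal, protonation of the iron enolate before it acylates, or poor face selectivity at C9. The fallback sets out from 9 and 16 and uses two known reactions in place of the cascade. The ordinary iron-hydride Giese coupling in a protic medium (Fe(acac)3, PhSiH3, EtOH/ethylene glycol, 60 °C) should give, after protonation of the enolate, the open Giese adduct F1, at which stage C9 epimers can be separated. The lactone is then closed in a separate polar step with DBU in MeCN (reversible enolisation of the α-branched aldehyde and Dieckmann-type C-acylation on the phenyl carbonate with loss of phenol), which comes back to the route at 18.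

Step 4. What may go wrong: insufficient discrimination between the two enantiotopic alkenes, or over-epoxidation. The fallback replaces desymmetrisation by resolution and sets out from 4. Epoxidation with mCPBA (NaHCO3, CH2Cl2, 0 °C) should give the racemic anti epoxide, that is 5 together with the enantiomeric epoxide F2. Acetolysis as in step 5 gives 6 together with the enantiomeric hydroxy acetate F3. Lipase B of Candida antarctica with vinyl acetate should then acetylate the C3 alcohol of the (3R) enantiomer only (the fast-reacting configuration for a secondary alcohol flanked by one large and one small group), giving diacetate F4; unreacted 6 is separated and the route is rejoined at 6.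

Step 12. What may go wrong: competing aldol addition of the methyl ketone enolate to the C15 aldehyde, or carbene-induced deformylation of the hindered α-formyl lactone. The fallback sets out from 18 and replaces the umpolung coupling by a reductive one. After equilibration of C13 with DBU, a ketyl-mediated aldehyde–ketone pinacol cyclisation with SmI2 (THF, t-BuOH, −78 °C) should give the cis-diol F5. Parikh–Doering oxidation (SO3·pyridine, DMSO, Et3N) of its secondary C15 alcohol then returns to the route at 19; the C13 epimer that cannot cyclise is recovered and re-equilibrated.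

**Further compounds**

F1 | step 11 | open Giese adduct: α-branched C15 aldehyde (C8–H) with the phenyl carbonate intact; C9 and C10 as in 18, C8 and C13 undefined | O=CC1CC(C(C)=O)CC[C@H]1[C@@]1(CC[C@H](O[Si](C)(C)C(C)(C)C)[C@@](C)(OC(C)=O)[C@H]1CO[Si](c1ccccc1)(c1ccccc1)C(C)(C)C)COC(=O)Oc1ccccc1
F2 | step 4 | enantiomer of epoxide 5 | CC1=CC[C@H]2O[C@@]2(C)[C@@H]1CO[Si](c1ccccc1)(c1ccccc1)C(C)(C)C
F3 | step 4 | enantiomer of hydroxy acetate 6 | CC1=CC[C@@H](O)[C@](C)(OC(C)=O)[C@@H]1CO[Si](c1ccccc1)(c1ccccc1)C(C)(C)C
F4 | step 4 | diacetate formed from F3 by acetylation of its C3 hydroxyl | CC1=CC[C@@H](OC(C)=O)[C@](C)(OC(C)=O)[C@@H]1CO[Si](c1ccccc1)(c1ccccc1)C(C)(C)C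
F5 | step 12 | cis-15,16-diol from pinacol closure of ring D (C15 secondary alcohol, C16 tertiary methyl carbinol), otherwise as 19 | CC1(O)C(O)[C@]23C[C@H]1CC[C@H]2[C@@]1(CC[C@H](O[Si](C)(C)C(C)(C)C)[C@@](C)(OC(C)=O)[C@H]1CO[Si](c1ccccc1)(c1ccccc1)C(C)(C)C)COC3=O
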